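**Plan**

1. Retrosynthesis (eudesmane numbering for the decalin–lactone half: C8 bears the lactone oxygen, C11 is the spiro carbon, C12 the carbonyl carbon, C13 the pyran CH2 next to C11): the γ-lactone is cut at C11–C12 and O–C8; the dihydropyran is then cut by a retro-hetero-Diels–Alder reaction (O–C11 and C13–CH2) into ent-β-elemenal (12) and the 1-methoxyvinyl decalin 21.
2. 21 goes back to (+)-alantolactone (13), whose C12 is removed by a Curtius rearrangement; 12 goes back to geraniol (1) and 3-methylbut-3-enoic acid (2).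
3. Forward order: elemane cyclohexane ring (Ireland–Claisen rearrangement, then carbonyl-ene ring closure) and enal; decalin enol ether from 13; dihydropyran ring by hetero-Diels–Alder reaction; spiro γ-lactone ring last.
4. Stereochemistry: the quaternary carbon and its neighbour in the elemane half come from the boron-controlled Claisen rearrangement, the third centre from the chair ene transition state; C4, C7, C10 and C8 (inverted twice) come from 13; the spiro carbon C11 is set in the key step by Felkin–Anh addition next to C7.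
5. Enabling feature: C11 is the ketal-type (anomeric) carbon of the dihydropyran ring and can be ionised to a ring oxocarbenium ion, while C8 of ring B lies 1,3 to it and can hold an α leaving group. A one-carbon nucleophile with a latent oxygen (an isocyanide standing in for CO2) can therefore bond to C11 through carbon and to C8 through oxygen in one flask; the methoxy, silyl, bromo and tert-butylamino groups are helpers that leave again.

Key step: step 15

Assumption: the (4S,5S)-bromoborane of step 2 (made beforehand from the commercial bis-sulfonamide and BBr3) is taken to deliver the (2R,3R)-acid 5; if the sense of induction proves opposite, its mirror-image form is used.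

Step 1
Reactants: 1 geraniol; 2 3-methylbut-3-enoic acid
Product: 3 geranyl 3-methylbut-3-enoate
Conditions: DCC, DMAP (cat.), CH2Cl2, 0 °C
Reagents that add atoms: none
Why: Steglich esterification of the primary allylic alcohol, run cold with little DMAP so that the β,γ-double bond of the acid should not move into conjugation.

Step 2
Reactants: 3 geranyl 3-methylbut-3-enoate
Product: 5 (2R,3R)-3-ethenyl-3,7-dimethyl-2-(prop-1-en-2-yl)oct-6-enoic acid, via boron ketene acetal 4 (not isolated)
Conditions: (4S,5S)-2-bromo-1,3-bis{[3,5-bis(trifluoromethyl)phenyl]sulfonyl}-4,5-diphenyl-1,3,2-diazaborolidine, Et3N, toluene–hexane, −78 °C, then 4 °C; aqueous work-up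
Reagents that add atoms: none
Why: Enantioselective Ireland–Claisen rearrangement through a chiral boron ketene acetal: soft enolisation should place the isopropenyl group cis to the geranyloxy oxygen, the chair transition state of the (E)-allyl unit (homoprenyl chain equatorial, isopropenyl axial) then gives the (2R*,3R*) relationship of the new quaternary and tertiary centres, and the C2-symmetric diazaborolidine selects the enantiotopic face.

Step 3
Reactants: 5 (2R,3R)-3-ethenyl-3,7-dimethyl-2-(prop-1-en-2-yl)oct-6-enoic acid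
Product: 6 (2R,3R)-3-ethenyl-3,7-dimethyl-2-(prop-1-en-2-yl)oct-6-en-1-ol
Conditions: LiAlH4, Et2O, 0 → 23 °C
Reagents that add atoms: none
Why: Hydride reduction of the carboxylic acid to the primary alcohol, which leaves the isolated alkenes and both stereocentres untouched.

Step 4
Reactants: 6 (2R,3R)-3-ethenyl-3,7-dimethyl-2-(prop-1-en-2-yl)oct-6-en-1-ol
Product: 7 (2R,3R)-3-ethenyl-3,7-dimethyl-2-(prop-1-en-2-yl)oct-6-enal
Conditions: Dess–Martin periodinane, pyridine, CH2Cl2, 0 °C
Reagents that add atoms: none
Why: Buffered Dess–Martin oxidation gives the β,γ-unsaturated aldehyde under neutral conditions, so the α-centre should neither epimerise nor conjugate; the aldehyde is used at once.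

Step 5
Reactants: 7 (2R,3R)-3-ethenyl-3,7-dimethyl-2-(prop-1-en-2-yl)oct-6-enal
Product: 8 (1R,2R,3R,6R)-3-ethenyl-3-methyl-2,6-di(prop-1-en-2-yl)cyclohexan-1-ol
Conditions: ZnBr2 (cat.), toluene, 0 °C
Reagents that add atoms: none
Why: Intramolecular carbonyl-ene cyclisation of the citronellal-to-isopulegol kind: the chair transition state keeps the existing isopropenyl group equatorial and places the new hydroxyl and the new isopropenyl group equatorial and trans, which sets the carbinol carbon and the third elemane stereocentre.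

Step 6
Reactants: 8 (1R,2R,3R,6R)-3-ethenyl-3-methyl-2,6-di(prop-1-en-2-yl)cyclohexan-1-ol
Product: 9 O-[(1R,2R,3R,6R)-3-ethenyl-3-methyl-2,6-di(prop-1-en-2-yl)cyclohexyl] S-methyl carbonodithioate
Conditions: NaH, CS2, then MeI, THF, 0 → 23 °C
Reagents that add atoms: carbon disulfide, S=C=S; iodomethane, CI
Why: Xanthate formation from the secondary alkoxide prepares the hydroxyl for radical removal without touching a stereocentre.

Step 7
Reactants: 9 O-[(1R,2R,3R,6R)-3-ethenyl-3-methyl-2,6-di(prop-1-en-2-yl)cyclohexyl] S-methyl carbonodithioate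
Product: 10 ent-β-elemene, (1R,2R,4S)-1-ethenyl-1-methyl-2,4-di(prop-1-en-2-yl)cyclohexane
Conditions: Bu3SnH (1 M), AIBN, toluene, 80 °C
Reagents that add atoms: none
Why: Barton–McCombie deoxygenation; the concentrated stannane should reduce the secondary radical before the slow homoallyl (1,2-vinyl) rearrangement, and the three remaining stereocentres are not involved.

Step 8
Reactants: 10 ent-β-elemene
Product: 12 ent-β-elemenal, 2-[(1S,3R,4R)-4-ethenyl-4-methyl-3-(prop-1-en-2-yl)cyclohexyl]prop-2-enal, via allylic alcohol 11 (not isolated)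
Conditions: SeO2 (cat.), t-BuOOH, CH2Cl2, 23 °C; then MnO2, CH2Cl2, 23 °C
Reagents that add atoms: tert-butyl hydroperoxide, CC(C)(C)OO
Why: Selenium dioxide allylic oxidation (ene reaction, then [2,3]-shift) should attack the methyl of the less hindered isopropenyl group on C4 of the ring, far from the quaternary carbon (the vinyl group has no allylic hydrogen), and MnO2 takes the allylic alcohol on to the enal; no stereocentre is formed.

Step 9
Reactants: 13 (+)-alantolactone
Product: 16 8β-(tert-butyldimethylsilyloxy)eudesma-5,11(13)-dien-12-oic acid, via lithium hydroxy carboxylate 14 (not isolated), via bis-silyl derivative 15 (not isolated)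
Conditions: LiOH, THF–H2O, 23 °C; solvent removed; TBSOTf, 2,6-lutidine, CH2Cl2, 0 → 23 °C; then MeOH–H2O, 23 °C
Reagents that add atoms: lithium hydroxide, [Li+].[OH-]; tert-butyldimethylsilyl trifluoromethanesulfonate, CC(C)(C)[Si](C)(C)OS(=O)(=O)C(F)(F)F
Why: Saponification of the lactone, silylation of carboxylate and hindered 8β-hydroxyl, and selective solvolysis of the silyl ester; the silyl ether blocks relactonisation and C8 keeps its configuration.

Step 10
Reactants: 16 8β-(tert-butyldimethylsilyloxy)eudesma-5,11(13)-dien-12-oic acid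
Product: 19 8β-(tert-butyldimethylsilyloxy)-12-noreudesm-5-en-11-one, via acyl azide 17 (not isolated), via vinyl isocyanate 18 (not isolated)
Conditions: (PhO)2P(O)N3, Et3N, toluene, 23 → 80 °C; then AcOH–H2O–THF, 0 → 23 °C
Reagents that add atoms: water, O
Why: Curtius rearrangement of the α-substituted acrylic acid to the 1-substituted vinyl isocyanate, whose mild hydrolysis gives the enamine and then the methyl ketone with loss of C12 as CO2; weakly acidic conditions are chosen so that the C5=C6 double bond should not move into conjugation and C7 should not epimerise.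

Step 11
Reactants: 19 8β-(tert-butyldimethylsilyloxy)-12-noreudesm-5-en-11-one
Product: 21 11-methoxy-8β-(tert-butyldimethylsilyloxy)-12-noreudesma-5,11(13)-diene, via dimethyl ketal 20 (not isolated)
Conditions: Me3SiOMe, Me3SiOTf (cat.), CH2Cl2, −78 °C; then i-Pr2NEt, Me3SiOTf, −20 → 0 °C
Reagents that add atoms: methoxytrimethylsilane, CO[Si](C)(C)C
Why: Silyl-triflate-catalysed ketalisation followed by amine-mediated elimination of methanol from the methoxycarbenium ion at the unhindered methyl group should give the less substituted methyl enol ether without strong base, so the β-silyloxy group is not eliminated.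

Step 12
Reactants: 21 11-methoxy-8β-(tert-butyldimethylsilyloxy)-12-noreudesma-5,11(13)-diene; 12 ent-β-elemenal
Product: 22 2-methoxy-2-(8β-silyloxy-decalinyl)-5-elemanyl-3,4-dihydro-2H-pyran (methyl ketal, both C11 epimers)
Conditions: Yb(fod)3 (cat.; fod = 6,6,7,7,8,8,8-heptafluoro-2,2-dimethyloctane-3,5-dionate), CH2Cl2, 23 °C
Reagents that add atoms: none
Why: Inverse-electron-demand hetero-Diels–Alder reaction of the enal (heterodiene) with the electron-rich 1,1-disubstituted enol ether: the carbonyl oxygen bonds to the methoxy-bearing carbon C11 and the enal β-carbon to the CH2 terminus; both C11 epimers are carried on because C11 is ionised in step 15.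

Step 13
Reactants: 22 methyl ketal with 8β-silyloxy group
Product: 23 methyl ketal with free 8β-hydroxyl
Conditions: Bu4NF, THF, 23 °C
Reagents that add atoms: none
Why: Fluoride cleavage of the silyl ether; the ketal and the enol ether are stable to these basic conditions.

Step 14
Reactants: 23 methyl ketal with free 8β-hydroxyl
Product: 24 methyl ketal with 8α-bromide
Conditions: CBr4, PPh3, 2,6-lutidine, CH2Cl2, 0 °C
Reagents that add atoms: carbon tetrabromide, BrC(Br)(Br)Br
Why: Appel bromination of the axial 8β-alcohol by SN2 inversion from the open α-face should give the equatorial 8α-bromide trans to the C7 substituent, with the pyridine base buffering traces of HBr.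

Step 15
Reactants: 24 methyl ketal with 8α-bromide; 25 tert-butyl isocyanide
Product: 30 CNP0175206.1 (target), via oxocarbenium triflate 26 (not isolated), via nitrilium triflate 27 (not isolated), via amide 28 (not isolated), via iminolactonium bromide 29 (not isolated)
Conditions: 25, Me3SiOTf, 2,6-di-tert-butyl-4-methylpyridine, CH2Cl2, −78 °C; H2O, −78 → 23 °C; MeCN, 60 °C; aq. NaOAc–AcOH (pH 4.5), 23 °C
Reagents that add atoms: tert-butyl isocyanide (25), CC(C)(C)[N+]#[C-]; water, O
Why: Proposed new method: Me3SiOTf should ionise the exocyclic methoxy group of the ketal (both C11 epimers of 24 converge) to the ring oxocarbenium ion 26, the isocyanide carbon adds to give nitrilium ion 27, water turns it into amide 28, the amide oxygen displaces the 8α-bromide and the N-tert-butyl iminolactonium salt 29 is hydrolysed to the lactone, so that the isocyanide carbon becomes C12 and both lactone oxygens come from water. The closest known reaction types are the Lewis-acid-mediated α-addition of isocyanides to acetals (Passerini-type) and the cyclisation of γ-halo amides to iminolactones, which hydrolyse to lactones. The γ-lactone ring closes by 5-exo-tet O-alkylation with inversion at C8, so the equatorial 8α-bromide gives the axial 8β-oxygen and the cis ring fusion. C11 is set under Felkin–Anh control by C7: the isocyanide enters on the face anti to the C7–C8 bond (the other face is shielded by the equatorial bromine), with the C=O+ bond near C7–C6 and C13 near H7, which after ring closure puts the pyran oxygen syn to H7 (11R). The step needs ionisation of the exocyclic rather than the ring C–O bond (the methoxy oxygen is the more basic one), capture of 26 before loss of H7 or H13 (a good carbon nucleophile in excess at −78 °C) and O- rather than N-alkylation of the amide (tert-butyl group, five-membered transition state); the equatorial bromide has no anti-periplanar hydrogen, which disfavours elimination, and the amide oxygen is a better neighbouring group than the C5=C6 double bond.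

**Compound list**

1 | geraniol, (2E)-3,7-dimethylocta-2,6-dien-1-ol | CC(C)=CCC/C(C)=C/CO | starting material
2 | 3-methylbut-3-enoic acid | CC(=C)CC(=O)O | starting material
3 | geranyl 3-methylbut-3-enoate | CC(C)=CCC/C(C)=C/COC(=O)CC(C)=C | intermediate
4 | boron ketene acetal of 3 (isopropenyl cis to the geranyloxy oxygen; boron in the (4S,5S)-diazaborolidine) | CC(C)=CCC/C(C)=C/CO/C(OB1N(S(=O)(=O)c2cc(cc(c2)C(F)(F)F)C(F)(F)F)[C@@H](c2ccccc2)[C@H](c2ccccc2)N1S(=O)(=O)c1cc(cc(c1)C(F)(F)F)C(F)(F)F)=C\C(C)=C | intermediate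
5 | (2R,3R)-3-ethenyl-3,7-dimethyl-2-(prop-1-en-2-yl)oct-6-enoic acid | OC(=O)[C@H](C(C)=C)[C@@](C)(C=C)CCC=C(C)C | intermediate
6 | (2R,3R)-3-ethenyl-3,7-dimethyl-2-(prop-1-en-2-yl)oct-6-en-1-ol | OC[C@H](C(C)=C)[C@@](C)(C=C)CCC=C(C)C | intermediate
7 | (2R,3R)-3-ethenyl-3,7-dimethyl-2-(prop-1-en-2-yl)oct-6-enal | O=C[C@H](C(C)=C)[C@@](C)(C=C)CCC=C(C)C | intermediate
8 | (1R,2R,3R,6R)-3-ethenyl-3-methyl-2,6-di(prop-1-en-2-yl)cyclohexan-1-ol | C=C[C@@]1(C)CC[C@H](C(C)=C)[C@@H](O)[C@@H]1C(C)=C | intermediate
9 | O-[(1R,2R,3R,6R)-3-ethenyl-3-methyl-2,6-di(prop-1-en-2-yl)cyclohexyl] S-methyl carbonodithioate | C=C[C@@]1(C)CC[C@H](C(C)=C)[C@@H](OC(=S)SC)[C@@H]1C(C)=C | intermediate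
10 | ent-β-elemene, (1R,2R,4S)-1-ethenyl-1-methyl-2,4-di(prop-1-en-2-yl)cyclohexane | C=C[C@@]1(C)CC[C@H](C(C)=C)C[C@@H]1C(C)=C | intermediate
11 | 2-[(1S,3R,4R)-4-ethenyl-4-methyl-3-(prop-1-en-2-yl)cyclohexyl]prop-2-en-1-ol | C=C[C@@]1(C)CC[C@H](C(=C)CO)C[C@@H]1C(C)=C | intermediate
12 | ent-β-elemenal, 2-[(1S,3R,4R)-4-ethenyl-4-methyl-3-(prop-1-en-2-yl)cyclohexyl]prop-2-enal | C=C[C@@]1(C)CC[C@H](C(=C)C=O)C[C@@H]1C(C)=C | intermediate
13 | (+)-alantolactone, (3aR,5S,8aR,9aR)-5,8a-dimethyl-3-methylidene-3a,5,6,7,8,8a,9,9a-octahydronaphtho[2,3-b]furan-2(3H)-one | C=C1C(=O)O[C@@H]2C[C@@]3(C)CCC[C@H](C)C3=C[C@H]12 | starting material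
14 | lithium 8β-hydroxyeudesma-5,11(13)-dien-12-oate (C4, C7, C10 as in alantolactone) | C=C(C(=O)[O-])[C@H]1C=C2[C@@H](C)CCC[C@]2(C)C[C@H]1O.[Li+] | intermediate
15 | tert-butyldimethylsilyl 8β-(tert-butyldimethylsilyloxy)eudesma-5,11(13)-dien-12-oate | C=C(C(=O)O[Si](C)(C)C(C)(C)C)[C@H]1C=C2[C@@H](C)CCC[C@]2(C)C[C@H]1O[Si](C)(C)C(C)(C)C | intermediate
16 | 8β-(tert-butyldimethylsilyloxy)eudesma-5,11(13)-dien-12-oic acid | C=C(C(=O)O)[C@H]1C=C2[C@@H](C)CCC[C@]2(C)C[C@H]1O[Si](C)(C)C(C)(C)C | intermediate
17 | 8β-(tert-butyldimethylsilyloxy)eudesma-5,11(13)-dien-12-oyl azide | C=C(C(=O)N=[N+]=[N-])[C@H]1C=C2[C@@H](C)CCC[C@]2(C)C[C@H]1O[Si](C)(C)C(C)(C)C | intermediate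
18 | 11-isocyanato-8β-(tert-butyldimethylsilyloxy)-12-noreudesma-5,11(13)-diene | C=C(N=C=O)[C@H]1C=C2[C@@H](C)CCC[C@]2(C)C[C@H]1O[Si](C)(C)C(C)(C)C | intermediate
19 | 8β-(tert-butyldimethylsilyloxy)-12-noreudesm-5-en-11-one (methyl ketone at C7) | CC(=O)[C@H]1C=C2[C@@H](C)CCC[C@]2(C)C[C@H]1O[Si](C)(C)C(C)(C)C | intermediate
20 | 11,11-dimethoxy-8β-(tert-butyldimethylsilyloxy)-12-noreudesm-5-ene | COC(C)(OC)[C@H]1C=C2[C@@H](C)CCC[C@]2(C)C[C@H]1O[Si](C)(C)C(C)(C)C | intermediate
21 | 11-methoxy-8β-(tert-butyldimethylsilyloxy)-12-noreudesma-5,11(13)-diene (1-methoxyvinyl group at C7) | C=C(OC)[C@H]1C=C2[C@@H](C)CCC[C@]2(C)C[C@H]1O[Si](C)(C)C(C)(C)C | intermediate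
22 | 2-methoxy-2-[(2S,3R,4aR,8S)-3-(tert-butyldimethylsilyloxy)-4a,8-dimethyl-2,3,4,4a,5,6,7,8-octahydronaphthalen-2-yl]-5-[(1S,3R,4R)-4-ethenyl-4-methyl-3-(prop-1-en-2-yl)cyclohexyl]-3,4-dihydro-2H-pyran (both epimers at the ketal carbon) | C=C[C@@]1(C)CC[C@H](C2=COC(OC)(CC2)[C@H]2C=C3[C@@H](C)CCC[C@]3(C)C[C@H]2O[Si](C)(C)C(C)(C)C)C[C@@H]1C(C)=C | intermediate
23 | as 22 with free 8β-hydroxyl (3R-hydroxy on the octahydronaphthalenyl group) | C=C[C@@]1(C)CC[C@H](C2=COC(OC)(CC2)[C@H]2C=C3[C@@H](C)CCC[C@]3(C)C[C@H]2O)C[C@@H]1C(C)=C | intermediate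
24 | as 22 with 8α-bromide in place of the silyloxy group (equatorial, trans to the C7 substituent) | C=C[C@@]1(C)CC[C@H](C2=COC(OC)(CC2)[C@H]2C=C3[C@@H](C)CCC[C@]3(C)C[C@@H]2Br)C[C@@H]1C(C)=C | intermediate
25 | tert-butyl isocyanide | CC(C)(C)[N+]#[C-] | starting material
26 | ring oxocarbenium triflate from 24 (C11=O+ in the dihydropyran ring, 8α-bromide) | C=C[C@@]1(C)CC[C@H](C2=C[O+]=C(CC2)[C@H]2C=C3[C@@H](C)CCC[C@]3(C)C[C@@H]2Br)C[C@@H]1C(C)=C.[O-]S(=O)(=O)C(F)(F)F | intermediate
27 | N-tert-butylnitrilium triflate at C11 (11R, 8α-bromide) | C=C[C@@]1(C)CC[C@H](C2=CO[C@@](CC2)(C#[N+]C(C)(C)C)[C@H]2C=C3[C@@H](C)CCC[C@]3(C)C[C@@H]2Br)C[C@@H]1C(C)=C.[O-]S(=O)(=O)C(F)(F)F | intermediate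
28 | N-tert-butyl carboxamide at C11 (11R, 8α-bromide) | C=C[C@@]1(C)CC[C@H](C2=CO[C@@](CC2)(C(=O)NC(C)(C)C)[C@H]2C=C3[C@@H](C)CCC[C@]3(C)C[C@@H]2Br)C[C@@H]1C(C)=C | intermediate
29 | N-tert-butyl iminolactonium bromide (target skeleton with C12=NH+–t-Bu in place of C12=O) | C=C[C@@]1(C)CC[C@H](C2=CO[C@@]3(CC2)C(=[NH+]C(C)(C)C)O[C@@H]2C[C@@]4(C)CCC[C@H](C)C4=C[C@@H]23)C[C@@H]1C(C)=C.[Br-] | intermediate
30 | CNP0175206.1, (3R,3aS,5S,8aR,9aR)-5'-[(1S,3R,4R)-4-ethenyl-4-methyl-3-(prop-1-en-2-yl)cyclohexyl]-5,8a-dimethyl-3',4',3a,5,6,7,8,8a,9,9a-decahydro-2H-spiro[naphtho[2,3-b]furan-3,2'-pyran]-2-one | C=C[C@@]1(C)CC[C@H](C2=CO[C@@]3(CC2)C(=O)O[C@@H]2C[C@@]4(C)CCC[C@H](C)C4=C[C@@H]23)C[C@@H]1C(=C)C | target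

**Step count and risks**

Total step count: 15. Longest linear sequence: 12 steps (steps 1–8, then 12–15).

Steps most likely to fail:

Step 15 (Proposed new method). What may go wrong: poor facial selectivity in the addition of the isocyanide to the oxocarbenium ion (giving the C11 epimer), ring-opening ionisation of the ketal or proton loss from the cation before it is captured, and sluggish O-alkylation at the hindered C8. The Felkin–Anh argument for C11 is a qualitative model and is the least secure point of the route. The fallback uses known chemistry, sets out from enal 12 and (+)-alantolactone 13 and comes back at 30: heating the two together neat or in toluene (110 °C, radical inhibitor) should give the target directly by an inverse-demand hetero-Diels–Alder reaction across the 11(13)-methylene group, the enal adding to the convex face of the cis-fused lactone. It makes no new compound.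

Step 11. What may go wrong: proton loss from C7 instead of from the methyl group in the elimination (giving the conjugated dienyl ether and loss of the C7 centre), or acid-induced migration of the C5=C6 double bond. The fallback sets out from ketone 19 and comes back at 21: kinetic deprotonation at the methyl group (KN(SiMe3)2, THF, −78 °C) and trapping with PhNTf2 should give the vinyl triflate F1. Miyaura borylation (B2pin2, PdCl2(PPh3)2, PPh3, KOPh, toluene, 50 °C) should give the alkenyl boronate F2. Copper-mediated etherification with methanol (Cu(OAc)2, Et3N, MeOH, air; Chan–Lam type) should then give 21.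

Step 8. What may go wrong: insufficient discrimination between the two isopropenyl groups, and over-oxidation. The fallback sets out from 10 and comes back at 12: ene-type allylic chlorination (NaOCl, AcOH, CH2Cl2, 0 °C) should give the allylic chloride F3, at which stage positional isomers can be removed, and oxidation with trimethylamine N-oxide (DMSO, 23 °C) should give 12.

**Further compounds**

F0 | step 15 | none | none
F1 | step 11 | 11-(trifluoromethanesulfonyloxy)-8β-(tert-butyldimethylsilyloxy)-12-noreudesma-5,11(13)-diene (vinyl triflate) | C=C(OS(=O)(=O)C(F)(F)F)[C@H]1C=C2[C@@H](C)CCC[C@]2(C)C[C@H]1O[Si](C)(C)C(C)(C)C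
F2 | step 11 | 11-(4,4,5,5-tetramethyl-1,3,2-dioxaborolan-2-yl)-8β-(tert-butyldimethylsilyloxy)-12-noreudesma-5,11(13)-diene (alkenyl boronate) | C=C(B1OC(C)(C)C(C)(C)O1)[C@H]1C=C2[C@@H](C)CCC[C@]2(C)C[C@H]1O[Si](C)(C)C(C)(C)C
F3 | step 8 | (1R,2R,4S)-4-(3-chloroprop-1-en-2-yl)-1-ethenyl-1-methyl-2-(prop-1-en-2-yl)cyclohexane (allylic chloride) | C=C[C@@]1(C)CC[C@H](C(=C)CCl)C[C@@H]1C(C)=C
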